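**Retrosynthetic overview**
- Feature: in the benzene ring (C1 carrying the ketone carbon C7, C2–OH, C3–4-methylpentyl, C4–OH, C5–H, C6–H) the 1,3-placed oxygens and the bare C5–C6 edge mark the arene as a 4-acyl-2-alkylcyclohexane-1,3-dione that has lost two hydrogens, so the arene is formed last by dehydrogenation.
- Key disconnection of that carbocycle: C1–C6 (conjugate addition) and C3–C4 (Claisen closure), giving the β-diketone C7–C1–C2–C3 (pyrrole on C7, side chain on C3) and methyl acrylate (C4–C5–C6).
- The β-diketone is cut at C1–C2 into 2-acetyl-4,5-dichloropyrrole (nucleophile) and methyl 6-methylheptanoate (acyl donor), so the N–H pyrrole carbonyl never has to act as the electrophile toward an enolate.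
- The acetylpyrrole comes from 4,5-dichloro-1H-pyrrole-2-carboxylic acid through its Weinreb amide; the N–H stays unprotected and is carried as its anion in the basic steps.
- Ring order: pyrrole bought intact; six-membered carbocycle closed in step 5; the same ring aromatized in step 6.

Key step: step 5

Remark on the chemistry: the β-diketone, the Michael adduct and the cyclohexanedione are tautomeric mixtures (the adduct racemic at an enolizable carbon); each is drawn as one tautomer, and the achiral target needs no stereochemical control.

**Step 1**
Reactants: 1 4,5-dichloro-1H-pyrrole-2-carboxylic acid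
Product: 3 4,5-dichloro-N-methoxy-N-methyl-1H-pyrrole-2-carboxamide, via acyl imidazolide 2 (not isolated)
Conditions: CDI (1.1 equiv), THF, rt; then MeNH(OMe)·HCl (1.3 equiv), rt
Reagents that add atoms: N,O-dimethylhydroxylamine hydrochloride, CNOC.Cl; 1,1'-carbonyldiimidazole, O=C(n1ccnc1)n1ccnc1 (its imidazole stays only in intermediate 2)
Why: Carbonyldiimidazole activation and amidation, in which the acid is converted with loss of CO2 into acyl imidazolide 2 and the hydroxylamine then displaces imidazole at the acyl carbon, while the weakly nucleophilic N–H of the electron-poor pyrrole should not compete.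

**Step 2**
Reactants: 3 4,5-dichloro-N-methoxy-N-methyl-1H-pyrrole-2-carboxamide
Product: 4 1-(4,5-dichloro-1H-pyrrol-2-yl)ethan-1-one
Conditions: MeMgBr (3.5 equiv), THF, 0 °C to rt; 1 M HCl
Reagents that add atoms: methylmagnesium bromide, C[Mg]Br
Why: Weinreb ketone synthesis, in which the first equivalent of MeMgBr removes the pyrrole N–H, a further equivalent adds to the amide, and the magnesium chelate of the tetrahedral adduct blocks a second addition until the acidic quench releases the methyl ketone.

**Step 3**
Reactants: 5 6-methylheptanoic acid
Product: 6 methyl 6-methylheptanoate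
Conditions: MeOH, H2SO4 (cat.), reflux
Reagents that add atoms: methanol, CO
Why: Fischer esterification, driven to completion by methanol as solvent.

**Step 4**
Reactants: 4 1-(4,5-dichloro-1H-pyrrol-2-yl)ethan-1-one; 6 methyl 6-methylheptanoate
Product: 7 1-(4,5-dichloro-1H-pyrrol-2-yl)-8-methylnonane-1,3-dione
Conditions: NaH (4 equiv), 6 (2 equiv), THF, 0 °C to reflux; 1 M HCl
Reagents that add atoms: none
Why: Crossed Claisen condensation, in which NaH removes the N–H and then a proton of the acetyl methyl (the only enolizable carbon of 4), the enolate is acylated by ester 6 with loss of methoxide, and irreversible deprotonation of the β-diketone pulls the equilibria, including reversible self-condensation of 6, toward 7.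

**Step 5**
Reactants: 7 1-(4,5-dichloro-1H-pyrrol-2-yl)-8-methylnonane-1,3-dione; 8 methyl acrylate
Product: 10 4-(4,5-dichloro-1H-pyrrole-2-carbonyl)-2-(4-methylpentyl)cyclohexane-1,3-dione (drawn as its bis-enol tautomer), via Michael adduct 9 (not isolated)
Conditions: 8 (1.05 equiv), KOt-Bu (0.2 equiv), THF/t-BuOH, 0 °C to rt; then KOt-Bu (4 equiv), THF, rt to 50 °C; 1 M HCl
Reagents that add atoms: none
Why: With only catalytic tert-butoxide the single carbon nucleophile present is the C1 enolate flanked by C7=O and C2=O, which adds to the β-carbon of acrylate 8 (C1–C6 bond) and is reprotonated to keto ester 9; the excess tert-butoxide added next holds 9 as its N,C1-dianion and reversibly generates the C3 carbanion, which attacks the ester carbonyl (C3–C4 bond) and expels methoxide. The closest known reaction type is the Michael–Claisen (Michael–Dieckmann) annulation of ketones, β-keto esters and β-diketones with acrylates to cyclohexane-1,3-diones. The six-membered carbocycle closes in the 6-(enolendo)-exo-trig mode, with the enolate bond C2=C3 inside the new ring and the ester C=O outside it. No stereocentre has to be controlled, because the C1 centre of 9 is enolizable and C1 and C3 of 10 are enolic. The step needs site selectivity among C1, C3 and the pyrrole nitrogen, and the substrate secures it through acidity (only C1 gives an irreversible carbon–carbon bond under catalytic base, N-alkylation being reversible) and through ring size (only C3 can reach the ester in a six-membered transition state, since C1 would close a four-membered ring). Deprotonation of the triketone product to a stabilized polyanion makes the closure irreversible, and the anionic pyrrolide and diketonate shield C7 and C2 from retro-Claisen cleavage by the methoxide released.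

**Step 6**
Reactants: 10 4-(4,5-dichloro-1H-pyrrole-2-carbonyl)-2-(4-methylpentyl)cyclohexane-1,3-dione
Product: 11 (4,5-dichloro-1H-pyrrol-2-yl)[2,4-dihydroxy-3-(4-methylpentyl)phenyl]methanone
Conditions: DDQ (1.1 equiv), 1,4-dioxane, 80 °C
Reagents that add atoms: none
Why: Quinone dehydrogenation, in which the dienol tautomer of 10 (C1=C2(OH)–C3=C4(OH)) transfers hydride from C6 to DDQ to give a cation delocalized over C6, C2 and C4 and stabilized by both oxygens, and loss of the C5 proton then gives the aromatic resorcinol, a conversion known for cyclohexane-1,3-diones and cyclohexadienes that should leave the deactivated dichloropyrrole and the saturated side chain untouched.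

**Compound list**
1 | 4,5-dichloro-1H-pyrrole-2-carboxylic acid | O=C(O)c1cc(Cl)c(Cl)[nH]1 | starting material
2 | (4,5-dichloro-1H-pyrrol-2-yl)(1H-imidazol-1-yl)methanone | O=C(c1cc(Cl)c(Cl)[nH]1)n1ccnc1 | intermediate
3 | 4,5-dichloro-N-methoxy-N-methyl-1H-pyrrole-2-carboxamide | CON(C)C(=O)c1cc(Cl)c(Cl)[nH]1 | intermediate
4 | 1-(4,5-dichloro-1H-pyrrol-2-yl)ethan-1-one | CC(=O)c1cc(Cl)c(Cl)[nH]1 | intermediate
5 | 6-methylheptanoic acid | CC(C)CCCCC(=O)O | starting material
6 | methyl 6-methylheptanoate | COC(=O)CCCCC(C)C | intermediate
7 | 1-(4,5-dichloro-1H-pyrrol-2-yl)-8-methylnonane-1,3-dione | CC(C)CCCCC(=O)CC(=O)c1cc(Cl)c(Cl)[nH]1 | intermediate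
8 | methyl acrylate | C=CC(=O)OC | starting material
9 | methyl 4-(4,5-dichloro-1H-pyrrole-2-carbonyl)-10-methyl-5-oxoundecanoate (racemic, enolizable centre) | COC(=O)CCC(C(=O)c1cc(Cl)c(Cl)[nH]1)C(=O)CCCCC(C)C | intermediate
10 | 4-(4,5-dichloro-1H-pyrrole-2-carbonyl)-2-(4-methylpentyl)cyclohexane-1,3-dione (bis-enol tautomer, no fixed stereocentre) | CC(C)CCCC1=C(O)CCC(C(=O)c2cc(Cl)c(Cl)[nH]2)=C1O | intermediate
11 | (4,5-dichloro-1H-pyrrol-2-yl)[2,4-dihydroxy-3-(4-methylpentyl)phenyl]methanone | CC(C)CCCc1c(O)ccc(C(=O)c2cc(Cl)c(Cl)[nH]2)c1O | target

**Step count**
Total steps: 6. Longest linear sequence: 5 steps (1 → 3 → 4 → 7 → 10 → 11, steps 1, 2, 4, 5 and 6).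

**Steps most likely to fail**

1. Step 5. The sequence may stall after the conjugate addition because too little of the C3 carbanion is populated in the polyanion. It may also be diverted by a second conjugate addition at C1, by N-alkylation of the pyrrolide, or by O- or N-acyl transfer to the ester. The fallback builds the same triketone by a different bond construction; it sets out from Weinreb amide 3 and comes back at 10. Commercial cyclohexane-1,3-dione, 4-methylpentanal and Hantzsch ester with catalytic L-proline in CH2Cl2 (Knoevenagel condensation followed by transfer hydrogenation) should give 2-(4-methylpentyl)cyclohexane-1,3-dione F1. Its dianion (LiN(i-Pr)2, 2.2 equiv, THF/HMPA, −78 to 0 °C) reacts at the terminal carbon C4, as is usual for β-diketone dianions. It is acylated there by 3 that has first been N-lithiated with LiN(SiMe3)2, and acidic work-up should deliver 10.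

2. Step 6. Hydride transfer may be outrun by covalent addition of the enol to the quinone, or the newly formed electron-rich resorcinol may be oxidized further at its benzylic CH2. The fallback replaces hydride abstraction by iodination–elimination with a temporary ether; it sets out from 10 and comes back at 11. I2 in refluxing MeOH (enol ether formation, α-iodination, loss of HI) should aromatize 10 to the 4-O-methyl ether (4,5-dichloro-1H-pyrrol-2-yl)[2-hydroxy-4-methoxy-3-(4-methylpentyl)phenyl]methanone F2, the hydrogen-bonded 2-OH staying free. BBr3 in CH2Cl2 (−78 °C to rt) then cleaves the aryl methyl ether to give 11.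

3. Step 4. Enolization of the poorly soluble sodium pyrrolide may be slow, so that self-condensation of the ester consumes the acyl donor before cross-acylation occurs. The fallback replaces the equilibrium condensation by irreversible acylation of a preformed dianion; it sets out from 4 and 6 and comes back at 7. Ester 6 is converted with MeNH(OMe)·HCl and i-PrMgCl (THF, −20 °C) into N-methoxy-N,6-dimethylheptanamide F3. Ketone 4 is converted into its N,C-dilithio derivative with LiN(i-Pr)2 (2.2 equiv, THF, −78 °C) and acylated by F3. The chelated tetrahedral adduct should persist until the acidic quench, so the β-diketone cannot protonate unreacted enolate, and work-up should give 7.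

**Further compounds**
F1 | step 5 | 2-(4-methylpentyl)cyclohexane-1,3-dione | CC(C)CCCC1C(=O)CCCC1=O
F2 | step 6 | (4,5-dichloro-1H-pyrrol-2-yl)[2-hydroxy-4-methoxy-3-(4-methylpentyl)phenyl]methanone | CC(C)CCCc1c(OC)ccc(C(=O)c2cc(Cl)c(Cl)[nH]2)c1O
F3 | step 4 | N-methoxy-N,6-dimethylheptanamide | CON(C)C(=O)CCCCC(C)C
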